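The first chemist and the second chemist stand before three runs of one reaction, starting material to product, and must say what the alder flask holds; it is charged like the ash run.

| flask | starting material | time |
|---|---|---|
| ash | 150 mM |  |
| elm | 90.0 mM |  |
| cedar | 300 mM |  |
| alder | 150 mM | 25 min |

- ash run (time / min: [product] / mM): 0.17: 6.0; 0.27: 10.1; 0.42: 13.6; 0.67: 21.2; 1.1: 32.4; 1.7: 43.3; 2.7: 55.7; 4.2: 65.0
- elm run (time / min: [product] / mM): 0.17: 4.1; 0.27: 7.0; 0.42: 9.2; 0.67: 14.6; 1.1: 21.3; 1.7: 28.5; 2.7: 35.9; 4.2: 40.3
- cedar run (time / min: [product] / mM): 0.17: 9.6; 0.27: 15.5; 0.42: 23.9; 0.67: 35.8; 1.1: 56.1; 1.7: 76.9; 2.7: 102.2; 4.2: 122.1

(readings scatter by 0.4 mM)

1. the power of [starting material] that the first rate follows, about the charge of the ash run; measure it at two percent of starting material made into product (one fixed amount of product, the same in the runs compared)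
2. product in the alder run at 25 min, as a share of the starting material charged

- Overall: starting material -> product.
- Constant volume, constant temperature.
- Bound and free are read together.
- An order is taken over about fifteen percent of the charge, up and down.

Both reckon in shares of the charge. At 4.2 min the ash run has made 43.3 %, the elm run 44.8 % and the cedar run 40.7 %. These shares lie close together, and both views accept them.

Now the blackboard. The first two ash readings give a forward constant of 0.244 min⁻¹ of the charge. The last three give a rate falling at 0.555 min⁻¹, which is faster than the forward constant. Call the difference, 0.311 min⁻¹, the excess fall: the part of the rate's decline per minute that starting material turning into product does not pay for. It is a reading and carries the scatter of those readings.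

The first chemist, who made the forecast, says “the cause looks like catalyst death”. In that view the rate dies and the product made stays; the forecast is 51 % (46 % to 60 %), with order 0.72.

The second chemist reads the excess as chemistry: product returning, and starting material leaking away. The constants of these two add up to the excess. The ash share is then a slow exponential minus a fast one running at the fall; once the fast one has faded, the two hold a steady ratio (a quasi-steady state), and product drains at return times leak over fall. An even split, which is this chemist's guess, gives 0.0435 min⁻¹. The ash share at 4.2 min is still rising, so this chemist sets that curve through it and carries the slow part to 25 min, which gives 19.9 %, below the low end of the forecast.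

The simulation gives order 0.80 and, in the alder run at 25 min, 21.8 %.

    starting material ⇌ product (0.3600 min⁻¹, 0.1368 min⁻¹)
    2 starting material ⇌ idle substrate dimer, settled at all times (2.210 L mol⁻¹)
    starting material → decomposed substrate (0.1944 min⁻¹)

The first chemist's view holds over the ash readings up to 4.2 min, where a stopping flask and a draining one both still rise. The main reason for the low alder figure is the loss of starting material to decomposed substrate: alder stands at 21.8 % with it and 69.1 % in the run without it. Give that loss 0.194 min⁻¹ of the excess fall and call the rest return; the drain becomes 0.0407 min⁻¹, and the same curve through the ash share gives 21.0 % at 25 min. Without the loss, the equilibrium share, forward over forward plus return, gives 67.6 %, beside the 69.1 % of that run.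

Readings and results stem from a simulated flask with constants of no real substance, noise included.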